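**Retrosynthetic overview**

- The target is the O4-(E)-p-coumarate, O3-acetate of (3R,4S)-3,7-dimethylocta-1,6-diene-3,4-diol 10. The acyl groups go on last: O4 (secondary) first, then O3 (tertiary), then the phenol is unmasked.
- The strategy rests on the anti C3/C4 diol: C3 is a fully substituted carbinol carrying CH3 and the C1=C2 vinyl group, and C4 is a secondary carbinol carrying the prenyl chain. This is what an (E)-2-methyl-2,3-epoxy alcohol gives when its CH2–O oxygen is moved onto C3 with inversion and its CH2 is extended to the vinyl group.
- Key disconnection: the C1=C2 bond and the tertiary C3–O bond, from epoxy alcohol 6 and trimethylsulfonium iodide 7 (Payne shift intercepted by dimethylsulfonium methylide).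
- 6 comes from Sharpless epoxidation of (E)-allylic alcohol 5, which comes from enoate 4, made from homoprenyl alcohol 1 and ylide 2.
- Rings: the benzene ring is purchased and the rest is acyclic. The only rings made are two oxiranes, first the Sharpless epoxide and then the transient terminal oxirane (C2, C3 and the oxygen that ends on C3); both are consumed in step 4.

Key step: step 4

Remark on the chemistry: the C10 chain is numbered as in linalool throughout (C1=C2 vinyl, C3 tertiary carbinol, C4 secondary carbinol, C6=C7 prenyl alkene); oxirane locants are used only in the names of 6 and 8.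

**Route**

Step 1
Reactants: 1 4-methylpent-3-en-1-ol; 2 ethyl 2-(triphenylphosphoranylidene)propanoate
Product: 4 ethyl (2E)-2,6-dimethylhepta-2,5-dienoate, via 4-methylpent-3-enal 3 (not isolated)
Conditions: Dess–Martin periodinane (1.3 equiv), 2 (2.5 equiv) present from the start, CH2Cl2, 0 °C → rt
Reagents that add atoms: none
Why: Dess–Martin oxidation in the presence of the stabilised ylide traps the isomerisation-prone β,γ-unsaturated aldehyde 3 as it forms, and the Wittig reaction of an α-methyl ester ylide should give the (E)-trisubstituted enoate (no stereocentre is set).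

Step 2
Reactants: 4 ethyl (2E)-2,6-dimethylhepta-2,5-dienoate
Product: 5 (2E)-2,6-dimethylhepta-2,5-dien-1-ol
Conditions: (i-Bu)2AlH (2.3 equiv), CH2Cl2, −78 → −20 °C; aq. potassium sodium tartrate (KNaC4H4O6) work-up
Reagents that add atoms: none
Why: Ester reduction with (i-Bu)2AlH at low temperature is a clean 1,2-reduction of an α,β-unsaturated ester to the allylic alcohol and leaves both alkenes and the E geometry untouched.

Step 3
Reactants: 5 (2E)-2,6-dimethylhepta-2,5-dien-1-ol
Product: 6 [(2S,3S)-2-methyl-3-(3-methylbut-2-en-1-yl)oxiran-2-yl]methanol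
Conditions: Ti(OiPr)4 (10 mol %), L-(+)-diethyl tartrate (12 mol %), t-BuOOH (2 equiv, anhydrous), 4 Å molecular sieves, CH2Cl2, −20 °C
Reagents that add atoms: tert-butyl hydroperoxide, CC(C)(C)OO
Why: In the Sharpless asymmetric epoxidation the titanium tartrate complex binds the allylic hydroxyl and delivers oxygen only to the adjacent alkene, L-(+)-diethyl tartrate giving the (2S,3S) epoxide of an (E)-2-methyl allylic alcohol (both stereocentres are set by the ligand), while the remote prenyl alkene has no directing hydroxyl and should stay intact.

Step 4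
Reactants: 6 [(2S,3S)-2-methyl-3-(3-methylbut-2-en-1-yl)oxiran-2-yl]methanol; 7 trimethylsulfonium iodide
Product: 10 (3R,4S)-3,7-dimethylocta-1,6-diene-3,4-diol, via terminal epoxide alkoxide 8 (not isolated), via sulfonium betaine 9 (not isolated)
Conditions: 7 (6 equiv), n-BuLi (5.5 equiv), THF, −10 °C; then 6, −10 °C → rt
Reagents that add atoms: none
Why: Deprotonated 6 equilibrates by Payne rearrangement with the terminal epoxide 8: the primary alkoxide attacks the methyl-bearing oxirane carbon from the rear (3-exo-tet closure of a new oxirane that is consumed again, so no ring remains), which places that oxygen on C3 with inversion and leaves the former epoxide oxygen on C4. Only 8 has an unhindered CH2, so dimethylsulfonium methylide opens it there to the betaine 9; a second equivalent of ylide deprotonates an S-methyl group, and the new ylide removes a proton from the neighbouring CH2 through a five-membered transition state, expelling dimethyl sulfide and forming the C1=C2 vinyl group. The closest known reaction type is the tandem Payne rearrangement/dimethylsulfonium methylide homologation of 2,3-epoxy alcohols to 1-alkene-3,4-diols, itself an extension of the ylide conversion of epoxides into one-carbon-homologated allylic alcohols. C3 is the only stereocentre that changes, and it is controlled by the stereospecific SN2 inversion, so the (E)-derived (2S,3S) epoxide can only give the anti (3R,4S) diol. The selectivity needed is attack of the ylide on the rearranged and not the original epoxide, which the trisubstituted, neopentyl-like oxirane of 6 secures; because the migration terminus is fully substituted the shift may be slow, so an excess of ylide and slow warming are planned.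

Step 5
Reactants: 11 p-coumaric acid, (2E)-3-(4-hydroxyphenyl)prop-2-enoic acid
Product: 13 (2E)-3-{4-[(tert-butyldimethylsilyl)oxy]phenyl}prop-2-enoic acid, via bis-silylated silyl ester 12 (not isolated)
Conditions: TBSCl (2.5 equiv), imidazole (5 equiv), DMF, rt; then AcOH/THF/H2O, rt
Reagents that add atoms: tert-butyldimethylsilyl chloride, CC(C)(C)[Si](C)(C)Cl
Why: Silylation of both the phenol and the acid followed by hydrolysis of the far more labile silyl ester leaves the phenol protected as its aryl silyl ether (protecting-group installation).

Step 6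
Reactants: 10 (3R,4S)-3,7-dimethylocta-1,6-diene-3,4-diol; 13 (2E)-3-{4-[(tert-butyldimethylsilyl)oxy]phenyl}prop-2-enoic acid
Product: 14 (3R,4S)-3-hydroxy-3,7-dimethylocta-1,6-dien-4-yl (2E)-3-{4-[(tert-butyldimethylsilyl)oxy]phenyl}prop-2-enoate
Conditions: 13 (1.1 equiv), DCC (1.2 equiv), 4-(dimethylamino)pyridine (0.2 equiv), CH2Cl2, 0 °C → rt
Reagents that add atoms: none
Why: In this Steglich esterification the acylpyridinium derived from 13 should acylate the secondary C4 hydroxyl while the fully substituted C3 hydroxyl is too hindered to react at room temperature, and C4 keeps its configuration because its C–O bond is not broken.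

Step 7
Reactants: 14 (3R,4S)-3-hydroxy-3,7-dimethylocta-1,6-dien-4-yl (2E)-3-{4-[(tert-butyldimethylsilyl)oxy]phenyl}prop-2-enoate
Product: 15 (3R,4S)-3-(acetyloxy)-3,7-dimethylocta-1,6-dien-4-yl (2E)-3-{4-[(tert-butyldimethylsilyl)oxy]phenyl}prop-2-enoate
Conditions: Ac2O (5 equiv), Et3N (6 equiv), 4-(dimethylamino)pyridine (1 equiv), CH2Cl2, rt → 40 °C
Reagents that add atoms: acetic anhydride, CC(=O)OC(C)=O
Why: 4-(Dimethylamino)pyridine-catalysed acetylation with acetic anhydride is the standard non-ionising way to acylate tertiary alcohols of the linalool type, so the tertiary allylic C3–O bond and its configuration should be retained and the aryl silyl ether and the cinnamate left alone.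

Step 8
Reactants: 15 (3R,4S)-3-(acetyloxy)-3,7-dimethylocta-1,6-dien-4-yl (2E)-3-{4-[(tert-butyldimethylsilyl)oxy]phenyl}prop-2-enoate
Product: 16 (3R,4S)-3-(acetyloxy)-3,7-dimethylocta-1,6-dien-4-yl (2E)-3-(4-hydroxyphenyl)prop-2-enoate (CNP0547742.1)
Conditions: Bu4NF (1.1 equiv), AcOH (1.2 equiv), THF, 0 °C
Reagents that add atoms: none
Why: Fluoride cleaves an aryl silyl ether far faster than it attacks carboxylic esters, and buffering with acetic acid keeps the liberated phenol protonated so that neither ester should be cleaved or migrate (desilylation).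

**Compound list**

1 | 4-methylpent-3-en-1-ol | CC(C)=CCCO | starting material
2 | ethyl 2-(triphenylphosphoranylidene)propanoate | CCOC(=O)C(C)=P(c1ccccc1)(c1ccccc1)c1ccccc1 | starting material
3 | 4-methylpent-3-enal (formed in the flask, not isolated) | CC(C)=CCC=O | intermediate
4 | ethyl (2E)-2,6-dimethylhepta-2,5-dienoate | CCOC(=O)/C(C)=C/CC=C(C)C | intermediate
5 | (2E)-2,6-dimethylhepta-2,5-dien-1-ol | OC/C(C)=C/CC=C(C)C | intermediate
6 | [(2S,3S)-2-methyl-3-(3-methylbut-2-en-1-yl)oxiran-2-yl]methanol | OC[C@]1(C)O[C@H]1CC=C(C)C | intermediate
7 | trimethylsulfonium iodide | C[S+](C)C.[I-] | starting material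
8 | (1S)-4-methyl-1-[(2R)-2-methyloxiran-2-yl]pent-3-en-1-ol (present as its lithium alkoxide, not isolated) | C[C@@]1(CO1)[C@@H](O)CC=C(C)C | intermediate
9 | [(3R,4S)-4-hydroxy-3,7-dimethyl-3-oxidooct-6-en-1-yl]dimethylsulfonium, inner salt (not isolated) | C[S+](C)CC[C@@](C)([O-])[C@@H](O)CC=C(C)C | intermediate
10 | (3R,4S)-3,7-dimethylocta-1,6-diene-3,4-diol | C=C[C@@](C)(O)[C@H](CC=C(C)C)O | intermediate
11 | p-coumaric acid, (2E)-3-(4-hydroxyphenyl)prop-2-enoic acid | O=C(O)/C=C/c1ccc(O)cc1 | starting material
12 | tert-butyldimethylsilyl (2E)-3-{4-[(tert-butyldimethylsilyl)oxy]phenyl}prop-2-enoate (not isolated) | CC(C)(C)[Si](C)(C)OC(=O)/C=C/c1ccc(O[Si](C)(C)C(C)(C)C)cc1 | intermediate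
13 | (2E)-3-{4-[(tert-butyldimethylsilyl)oxy]phenyl}prop-2-enoic acid | O=C(O)/C=C/c1ccc(O[Si](C)(C)C(C)(C)C)cc1 | intermediate
14 | (3R,4S)-3-hydroxy-3,7-dimethylocta-1,6-dien-4-yl (2E)-3-{4-[(tert-butyldimethylsilyl)oxy]phenyl}prop-2-enoate | C=C[C@@](C)(O)[C@H](CC=C(C)C)OC(=O)/C=C/c1ccc(O[Si](C)(C)C(C)(C)C)cc1 | intermediate
15 | (3R,4S)-3-(acetyloxy)-3,7-dimethylocta-1,6-dien-4-yl (2E)-3-{4-[(tert-butyldimethylsilyl)oxy]phenyl}prop-2-enoate | C=C[C@@](C)(OC(C)=O)[C@H](CC=C(C)C)OC(=O)/C=C/c1ccc(O[Si](C)(C)C(C)(C)C)cc1 | intermediate
16 | (3R,4S)-3-(acetyloxy)-3,7-dimethylocta-1,6-dien-4-yl (2E)-3-(4-hydroxyphenyl)prop-2-enoate | C=C[C@@](C)(OC(C)=O)[C@H](CC=C(C)C)OC(=O)/C=C/c1ccc(O)cc1 | target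

**Step count and risks**

Total step count: 8. Longest linear sequence: 7 steps (steps 1, 2, 3, 4, 6, 7, 8); step 5 prepares the acid fragment.

Steps most likely to fail:

1. Step 4. The Payne shift must occur at a fully substituted carbon, as a lithium alkoxide in THF. If it is too slow, the ylide is lost to its own decomposition or reacts unselectively, and 6 is recovered or degraded. The fallback avoids the shift by making the terminal epoxide as an isolated compound. It sets out from 1, which is oxidised to 4-methylpent-3-enal 3 (Dess–Martin periodinane, NaHCO3, CH2Cl2, 0 °C, used cold without purification). Addition of isopropenylmagnesium bromide, CH2=C(CH3)MgBr (THF, −78 °C) gives racemic 2,6-dimethylhepta-1,5-dien-3-ol F1. Sharpless kinetic resolution (Ti(OiPr)4, L-(+)-diisopropyl tartrate, t-BuOOH 0.6 equiv, 4 Å molecular sieves, CH2Cl2, −20 °C) should epoxidise the (S) enantiomer preferentially, with the erythro selectivity usual for secondary allylic alcohols. This gives epoxy alcohol 8 in neutral, isolable form and leaves the (R) alcohol behind. Treating 8 with the ylide from 7 and n-BuLi (THF, −10 °C → rt) opens an existing terminal epoxide with no rearrangement needed, and the fallback comes back to the route at diol 10.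

2. Step 7. The tertiary C3 hydroxyl lies between a quaternary centre and an acyloxy-bearing carbon and may acetylate very slowly. Under forcing conditions the coumaroyl group can migrate from O4 to O3 (the freed secondary hydroxyl is then acetylated instead), or the tertiary allylic C–O bond can ionise. The fallback reverses the order of the two acylations through a cyclic orthoester. It sets out from diol 10, which with trimethyl orthoacetate and pyridinium p-toluenesulfonate (CH2Cl2, rt) gives the cyclic orthoacetate (4R,5S)-4-ethenyl-2-methoxy-2,4-dimethyl-5-(3-methylbut-2-en-1-yl)-1,3-dioxolane F2. Brief treatment with aqueous acetic acid should open the derived hemiorthoester with release of the less hindered secondary oxygen, as is usual for kinetic orthoester opening. That leaves the acetyl group on the tertiary oxygen, in (3R,4S)-4-hydroxy-3,7-dimethylocta-1,6-dien-3-yl acetate F3. The secondary hydroxyl of F3 is then esterified with the mixed anhydride of 13 (2,4,6-trichlorobenzoyl chloride, Et3N, toluene; then F3, 4-(dimethylamino)pyridine, 0 °C, kept cold to suppress acetyl migration). The fallback comes back to the route at 15.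

3. Step 6. The secondary hydroxyl is next to a quaternary carbinol carbon and the activated cinnamoyl donor is a weak electrophile. Acylation may stall while the O-acylisourea rearranges to the N-acylurea or is diverted to the anhydride. The fallback builds the cinnamate on the substrate. It sets out from 10, whose O4 is acylated with the small, unconjugated diethylphosphonoacetic acid (DCC, 4-(dimethylamino)pyridine cat., CH2Cl2, 0 °C) to give (3R,4S)-3-hydroxy-3,7-dimethylocta-1,6-dien-4-yl 2-(diethoxyphosphoryl)acetate F4. Horner–Wadsworth–Emmons olefination of F4 with commercial 4-[(tert-butyldimethylsilyl)oxy]benzaldehyde (LiCl, DBU, MeCN, rt) should be E-selective, and the fallback comes back to the route at 14.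

**Further compounds**

F1 | step 4 | racemic 2,6-dimethylhepta-1,5-dien-3-ol | CC(=C)C(O)CC=C(C)C
F2 | step 7 | (4R,5S)-4-ethenyl-2-methoxy-2,4-dimethyl-5-(3-methylbut-2-en-1-yl)-1,3-dioxolane (both epimers at C2) | C=C[C@@]1(C)OC(C)(OC)O[C@H]1CC=C(C)C
F3 | step 7 | (3R,4S)-4-hydroxy-3,7-dimethylocta-1,6-dien-3-yl acetate | C=C[C@@](C)(OC(C)=O)[C@H](CC=C(C)C)O
F4 | step 6 | (3R,4S)-3-hydroxy-3,7-dimethylocta-1,6-dien-4-yl 2-(diethoxyphosphoryl)acetate | C=C[C@@](C)(O)[C@H](CC=C(C)C)OC(=O)CP(=O)(OCC)OCC
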